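A direct plan would keep ring A from the chiral pool and close ring B late: (R)-linalool A1 would be epoxidised and cyclised to cis-furanoid linalool oxide A2, the vinyl group homologated to a β-keto ester and annulated to a 3-acylfuran, and the bromoacetyl methyl ketone A3 closed at C9–C10 by a SmI2 Reformatsky-type aldol to the furan-bridged hydroxy ketone A4; syn reduction, methacrylation, singlet-oxygen oxidation of the furan to hydroxybutenolide A5, dehydration, desilylation and acetylation would finish.
Weak point 1, the SmI2 closure of the ten-membered ring from open-chain A3: an end-to-end medium-ring closure against entropy and transannular strain, which must beat intermolecular aldol addition and reduction of the α-alkoxy ketone and sets C10 only through an assumed chelate.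
Weak point 2, the dehydration of the hydroxyisopropyl group and its oxidative cleavage back to a methyl ketone, with a silyl ether put on and taken off C13: redox and protecting-group traffic that builds no skeletal bond inside a linear run of fifteen steps.
Weak point 3, the late photooxygenation of the furan and the base-induced dehydration of A5 with the methacrylate already in place: a β-alkoxy ketone stage at which ring A can open by β-elimination, reached only after nearly all material has been invested.

**Retrosynthetic overview**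
Ring A (C1–C4, the ring oxygen, C15) is read as a dearomatised 2-methylfuran: its Diels–Alder adduct with a 3-bromopropiolate is a 7-oxanorbornane that already holds the 1,4-epoxy bridge with H on C1 and CH3 on C4.
Ring B is not closed end to end but grown out of the six-membered carbocycle C1–C2–C3–C4–C5–C10 of that bicycle: exo aldol (C5–C6) and exo alkynylation (C10–C9) place a 2-silyloxyvinyl group and an ethoxyethynyl carbinol cis, and an anionic acetylenic oxy-Cope shift cuts C5–C10 and forms C7–C8.
The shift delivers C6, C8 and C10 as silyl enol ether, ethyl enol ether and ketone. Methyl addition (C10), enol acylation with intramolecular Knoevenagel condensation of an acetoxypyruvoyl unit (lactone, C11–C13, 13-acetate at its final oxidation level) and 1,3-syn reduction (C8) then follow without protecting-group steps.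
Ring order: A by cycloaddition, B by ring expansion, lactone last. This avoids the medium-ring cyclisation, the dehydration/re-oxidation detour and the furan photooxygenation.

Key step: step 10

Assumption: the salt of the required ketal acid with one enantiomer of 1-phenylethylamine is taken to be the less soluble one; that enantiomer is to be used.

Step 1
Reactants: 1 methyl propiolate
Product: 2 methyl 3-bromopropiolate
Conditions: N-bromosuccinimide, AgNO3 (cat.), acetone, rt
Reagents that add atoms: N-bromosuccinimide, O=C1CCC(=O)N1Br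
Why: Silver-catalysed electrophilic bromination of the terminal alkyne C–H (through the silver acetylide) should give the 1-bromoalkyne; no stereocentre is involved.

Step 2
Reactants: 2 methyl 3-bromopropiolate; 3 2-methylfuran
Product: 4 methyl (1R,4S)-3-bromo-1-methyl-7-oxabicyclo[2.2.1]hepta-2,5-diene-2-carboxylate (formed as the racemate)
Conditions: benzene, 80 °C (sealed vessel); chromatographic removal of the minor regioisomer
Reagents that add atoms: none
Why: In this thermal Diels–Alder reaction the more nucleophilic unsubstituted α-carbon of 2-methylfuran should bond to the bromine-bearing β-carbon of the alkynoate, so the ester carbon (future C5 with C6) ends next to the methyl bridgehead (future C4) and the bromine-bearing carbon (future C10) next to the H bridgehead (future C1); both bridgeheads form together, as a racemate.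

Step 3
Reactants: 4 bromodiene ester
Product: 5 methyl (1R,2S,4S)-3,3-dimethoxy-1-methyl-7-oxabicyclo[2.2.1]hept-5-ene-2-carboxylate (racemic; ester endo)
Conditions: NaOMe, MeOH, 0 °C to rt
Reagents that add atoms: sodium methoxide, [Na+].[O-]C; methanol, CO
Why: Addition–elimination of methoxide on the β-bromo acrylate followed by conjugate addition of methanol should give the β-keto ester as its dimethyl ketal, and protonation of the ester enolate from the exo face should leave the ester endo.

Step 4
Reactants: 5 unsaturated ketal ester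
Product: 6 methyl (1R,2S,4S)-3,3-dimethoxy-1-methyl-7-oxabicyclo[2.2.1]heptane-2-carboxylate (racemic)
Conditions: H2 (1 atm), Pd/C, EtOAc, rt
Reagents that add atoms: none
Why: Catalytic hydrogenation of the strained disubstituted alkene from the exo face gives C2 and C3 as CH2 groups and removes the possibility of a retro-Diels–Alder reaction.

Step 5
Reactants: 6 racemic ketal ester
Product: 7 (1R,2S,4S)-3,3-dimethoxy-1-methyl-7-oxabicyclo[2.2.1]heptane-2-carboxylic acid (single enantiomer)
Conditions: LiOH, THF/H2O, rt; 1-phenylethylamine (enantiomer chosen to crystallise with 7), EtOAc/EtOH, fractional crystallisation of the salt; then 1 M HCl, 0 °C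
Reagents that add atoms: lithium hydroxide, [Li+].[OH-]
Why: Saponification and classical resolution through diastereomeric ammonium salts fix the absolute configuration of both bridgeheads (future C1 S and C4 R), which no later step touches.

Step 6
Reactants: 7 resolved ketal acid
Product: 8 (1S,4R)-4-methyl-7-oxabicyclo[2.2.1]heptan-2-one
Conditions: 2 M HCl, THF, 45 °C
Reagents that add atoms: water, O
Why: Acid hydrolysis of the ketal and decarboxylation of the resulting β-keto acid (through the endocyclic enol) give the ketone with C=O next to the H bridgehead; the carboxyl group that steered the cycloaddition is removed so that C5 can be set by C–C bond formation.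

Step 7
Reactants: 8 bicyclic ketone; 9 acetaldehyde; 10 ethoxyacetylene
Product: 12 (1S,4R)-2-exo-(ethoxyethynyl)-3-exo-(1-hydroxyethyl)-4-methyl-7-oxabicyclo[2.2.1]heptan-2-endo-ol (side-chain carbinol epimers), via lithium aldolate 11 (not isolated)
Conditions: LiN(iPr)2, THF, –78 °C; MeCHO; then LiC≡COEt (from 10 and n-BuLi), –78 to –30 °C; aq. NH4Cl
Reagents that add atoms: none
Why: The lithium enolate (only C5 can be deprotonated, C1 being a bridgehead) should add to acetaldehyde from the exo face (aldol addition, as known for 7-oxabicyclo[2.2.1]heptan-2-one enolates), and the regenerated ketone should take the rod-like lithium acetylide from the exo face as well (1,2-addition, the aldolate oxygen on that face helping delivery), so both new carbon substituents are exo and cis; the side-chain carbinol centre is lost in step 8.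

Step 8
Reactants: 12 diol
Product: 13 1-[(1S,2R,3S,4R)-2-(ethoxyethynyl)-2-hydroxy-4-methyl-7-oxabicyclo[2.2.1]heptan-3-yl]ethan-1-one (alkynyl and acetyl exo)
Conditions: Dess–Martin periodinane, NaHCO3, CH2Cl2, 0 °C
Reagents that add atoms: none
Why: Dess–Martin oxidation converts the secondary alcohol into the methyl ketone (C6, C7) under buffered, non-basic conditions that should spare the tertiary propargylic alcohol and the acid-sensitive ynol ether and not epimerise C5.

Step 9
Reactants: 13 β-hydroxy ketone
Product: 14 (1S,4R)-2-exo-(ethoxyethynyl)-4-methyl-3-exo-{1-[(triisopropylsilyl)oxy]ethenyl}-7-oxabicyclo[2.2.1]heptan-2-endo-ol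
Conditions: LiN(iPr)2 (2.2 equiv), THF, –78 °C (13 added to the base); iPr3SiOTf (1.05 equiv), DMPU, –78 °C; aq. NaHCO3
Reagents that add atoms: triisopropylsilyl trifluoromethanesulfonate, CC(C)[Si](C(C)C)(C(C)C)OS(=O)(=O)C(F)(F)F
Why: Double deprotonation gives the alkoxide and the kinetic methyl-side enolate (C5–H is tertiary and hindered), and O-silylation of the enolate gives the regiodefined silyl enol ether C6=C7, while the hindered tertiary lithium alkoxide should stay unsilylated; inverse addition at –78 °C should outrun retro-aldol cleavage.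

Step 10
Reactants: 14 cis-disposed alkynyl carbinol and silyl enol ether
Product: 16 (1S,6E,8R)-4-ethoxy-8-methyl-6-[(triisopropylsilyl)oxy]-11-oxabicyclo[6.2.1]undeca-3,6-dien-2-one (germacrane numbering: C10 ketone; C8 ethyl enol ether; C6 silyl enol ether with C5=C6; C8=C9 geometry of no consequence), via potassium allenolate 15 (not isolated)
Conditions: KH, 18-crown-6, THF, 0 °C to rt; pH 7 phosphate buffer at –78 °C
Reagents that add atoms: none
Why: KH/18-crown-6 should give the naked potassium alkoxide of 14, which undergoes a concerted anionic [3,3] sigmatropic shift (acetylenic oxy-Cope rearrangement) across the 1,5-enyne C8≡C9–C10(O–)–C5–C6=C7: the strained C5–C10 bond of the oxanorbornane breaks, C7–C8 forms, and allenolate 15 is protonated at C9 on work-up to the β-ethoxy enone. The closest known reaction type is the anionic oxy-Cope ring expansion by four carbons of 1-alkynyl-2-alkenylcycloalkanols and of 2-alkenylbicyclo[2.2.1]heptan-2-ols to bicyclo[6.2.1]undecenones. Ring B (ten-membered carbocycle, nine-membered when counted through the ring A oxygen) is thus not closed end to end but made by four-atom enlargement of the six-membered ring C1–C2–C3–C4–C5–C10 through a boat-like six-centre transition state on the exo face, while ring A stays intact. No new stereocentre is kept (C8 becomes sp2), but the C5=C6 geometry is set: only the rotamer with C7 over the bicycle and the silyloxy group pointing outward lets C7 reach C8, which puts C4 and C7 cis (5E) as the ring demands; C1 and C4 are not touched. The step needs the two π groups cis on C10 and C5 (secured by the exo aldol and exo alkynylation of step 7), a [3,3] shift faster than O-to-O silyl transfer (hence the bulky triisopropylsilyl group) and faster than heterolytic cleavage (C5 carries no anion-stabilising group once the ketone is an enol ether); relief of the oxanorbornane strain and formation of the conjugated enolate should make it irreversible.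

Step 11
Reactants: 16 ring-expanded β-ethoxy enone
Product: 18 (1S,2R,6E,8R)-2-hydroxy-2,8-dimethyl-6-[(triisopropylsilyl)oxy]-11-oxabicyclo[6.2.1]undec-6-en-4-one (germacrane numbering: 10R tertiary alcohol; C8 ketone; C6 silyl enol ether), via tertiary carbinol 17 (not isolated)
Conditions: MeMgBr, CH2Cl2/Et2O, –78 to –20 °C; aq. NH4Cl; crude 17 then oxalic acid (cat.), THF/H2O, 0 °C
Reagents that add atoms: methylmagnesium bromide, C[Mg]Br; water, O
Why: 1,2-Addition of the Grignard reagent to the vinylogous ester carbonyl under Cram chelate control (magnesium held between the C10 carbonyl oxygen and the ring A oxygen, attack from the side of H1) should set C10 (R), and mild aqueous acid should hydrolyse the ethyl enol ether to the C8 ketone (an interrupted Stork–Danheiser sequence) while the tertiary alcohol and the more robust silyl enol ether remain; a shift of the silyl enol ether into conjugation with C8 would not matter for step 13.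

Step 12
Reactants: 19 bromopyruvic acid
Product: 20 3-acetoxy-2-oxopropanoic acid
Conditions: KOAc (2.2 equiv), DMF, rt; then 1 M HCl, extraction
Reagents that add atoms: potassium acetate, CC(=O)[O-].[K+]
Why: SN2 displacement of the activated α-bromo ketone by acetate installs the future 13-acetate on the three-carbon unit C11–C12–C13.

Step 13
Reactants: 18 silyl enol ether ketone; 20 3-acetoxy-2-oxopropanoic acid
Product: 23 (1S,4R,5E,10R)-13-acetoxy-10-hydroxy-8-oxo-1,4-epoxygermacra-5,7(11)-dien-12,6-olide, via 3-acetoxy-2-oxopropanoyl chloride 21 (not isolated), via enol pyruvate ester 22 (not isolated)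
Conditions: 20, 1-chloro-N,N,2-trimethylprop-1-en-1-amine, CH2Cl2, 0 °C; then 18, Bu4N[Ph3SiF2] (added slowly), CH2Cl2, –40 to 0 °C; then Et3N (cat.), 0 °C to rt
Reagents that add atoms: none
Why: Fluoride-triggered O-acylation of the silyl enol ether by the α-keto acid chloride (the enolate is trapped as it forms, so it should neither C-acylate nor open ring A) gives enol ester 22, whose C7 methylene (α to the C8 ketone) should add to the pyruvoyl ketone in a 5-membered intramolecular aldol (Knoevenagel-type) condensation and lose water; the ring fixes the C7=C11 geometry, C5=C6 (E) is carried over from 16, and C12 and C13 arrive at their final oxidation level.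

Step 14
Reactants: 23 8-oxo butenolide
Product: 24 (1S,4R,5E,8S,10R)-13-acetoxy-8,10-dihydroxy-1,4-epoxygermacra-5,7(11)-dien-12,6-olide
Conditions: Et2BOMe, THF/MeOH, –78 °C; NaBH4; AcOH; MeOH co-evaporation
Reagents that add atoms: none
Why: In the Narasaka–Prasad reduction boron ties the C10 oxygen and the C8 carbonyl into a six-membered chelate, and external hydride should attack the activated ketone 1,2 on the face that gives the 1,3-syn diol, which is (8S) next to (10R); the lactone and the acetate should survive at –78 °C.

Step 15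
Reactants: 24 8,10-diol
Product: 25 CNP0516045.1, (1S,4R,5E,8S,10R)-13-acetoxy-10-hydroxy-8-(methacryloyloxy)-1,4-epoxygermacra-5,7(11)-dien-12,6-olide
Conditions: methacrylic anhydride, Et3N, DMAP (cat.), CH2Cl2, –20 to 0 °C
Reagents that add atoms: methacrylic anhydride, C=C(C)C(=O)OC(=O)C(C)=C
Why: DMAP-catalysed acylation should esterify the secondary C8 hydroxyl, whereas the tertiary C10 hydroxyl is too hindered to react at low temperature.

**Compound list**

1 | methyl propiolate | C#CC(=O)OC | starting material
2 | methyl 3-bromopropiolate | BrC#CC(=O)OC | intermediate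
3 | 2-methylfuran | Cc1ccco1 | starting material
4 | methyl (1R,4S)-3-bromo-1-methyl-7-oxabicyclo[2.2.1]hepta-2,5-diene-2-carboxylate (racemic; the enantiomer carried on is drawn) | C[C@]12C=C[C@H](O1)C(Br)=C2C(=O)OC | intermediate
5 | methyl (1R,2S,4S)-3,3-dimethoxy-1-methyl-7-oxabicyclo[2.2.1]hept-5-ene-2-carboxylate (racemic; ester endo) | C[C@]12C=C[C@H](O1)C(OC)(OC)[C@H]2C(=O)OC | intermediate
6 | methyl (1R,2S,4S)-3,3-dimethoxy-1-methyl-7-oxabicyclo[2.2.1]heptane-2-carboxylate (racemic) | C[C@]12CC[C@H](O1)C(OC)(OC)[C@H]2C(=O)OC | intermediate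
7 | (1R,2S,4S)-3,3-dimethoxy-1-methyl-7-oxabicyclo[2.2.1]heptane-2-carboxylic acid | C[C@]12CC[C@H](O1)C(OC)(OC)[C@H]2C(O)=O | intermediate
8 | (1S,4R)-4-methyl-7-oxabicyclo[2.2.1]heptan-2-one | C[C@]12CC[C@H](O1)C(=O)C2 | intermediate
9 | acetaldehyde | CC=O | starting material
10 | ethoxyacetylene (ethoxyethyne) | C#COCC | starting material
11 | lithium 1-[(1S,4R)-4-methyl-2-oxo-7-oxabicyclo[2.2.1]heptan-3-exo-yl]ethan-1-olate (carbinol epimers) | C[C@]12CC[C@H](O1)C(=O)[C@@H]2C(C)[O-].[Li+] | intermediate
12 | (1S,4R)-2-exo-(ethoxyethynyl)-3-exo-(1-hydroxyethyl)-4-methyl-7-oxabicyclo[2.2.1]heptan-2-endo-ol (carbinol epimers) | C[C@]12CC[C@H](O1)[C@](O)(C#COCC)[C@@H]2C(C)O | intermediate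
13 | 1-[(1S,2R,3S,4R)-2-(ethoxyethynyl)-2-hydroxy-4-methyl-7-oxabicyclo[2.2.1]heptan-3-yl]ethan-1-one | C[C@]12CC[C@H](O1)[C@](O)(C#COCC)[C@@H]2C(C)=O | intermediate
14 | (1S,4R)-2-exo-(ethoxyethynyl)-4-methyl-3-exo-{1-[(triisopropylsilyl)oxy]ethenyl}-7-oxabicyclo[2.2.1]heptan-2-endo-ol | C[C@]12CC[C@H](O1)[C@](O)(C#COCC)[C@@H]2C(=C)O[Si](C(C)C)(C(C)C)C(C)C | intermediate
15 | potassium allenolate from the [3,3] shift of 14 (C10(O–)=C9=C8(OEt); C5=C6 silyl enol ether) | C[C@]12CC[C@H](O1)C([O-])=C=C(OCC)C/C(O[Si](C(C)C)(C(C)C)C(C)C)=C\2.[K+] | intermediate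
16 | (1S,6E,8R)-4-ethoxy-8-methyl-6-[(triisopropylsilyl)oxy]-11-oxabicyclo[6.2.1]undeca-3,6-dien-2-one | C[C@]12CC[C@H](O1)C(=O)C=C(OCC)C/C(O[Si](C(C)C)(C(C)C)C(C)C)=C\2 | intermediate
17 | (1S,2R,6E,8R)-4-ethoxy-2,8-dimethyl-6-[(triisopropylsilyl)oxy]-11-oxabicyclo[6.2.1]undeca-3,6-dien-2-ol | C[C@]12CC[C@H](O1)[C@](C)(O)C=C(OCC)C/C(O[Si](C(C)C)(C(C)C)C(C)C)=C\2 | intermediate
18 | (1S,2R,6E,8R)-2-hydroxy-2,8-dimethyl-6-[(triisopropylsilyl)oxy]-11-oxabicyclo[6.2.1]undec-6-en-4-one | C[C@]12CC[C@H](O1)[C@](C)(O)CC(=O)C/C(O[Si](C(C)C)(C(C)C)C(C)C)=C\2 | intermediate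
19 | bromopyruvic acid (3-bromo-2-oxopropanoic acid) | OC(=O)C(=O)CBr | starting material
20 | 3-acetoxy-2-oxopropanoic acid | CC(=O)OCC(=O)C(O)=O | intermediate
21 | 3-acetoxy-2-oxopropanoyl chloride | CC(=O)OCC(=O)C(Cl)=O | intermediate
22 | (1S,6E,8R,10R)-10-hydroxy-8,10-dimethyl-4-oxo-11-oxabicyclo[6.2.1]undec-6-en-6-yl 3-acetoxy-2-oxopropanoate (enol ester of 18) | C[C@]12CC[C@H](O1)[C@](C)(O)CC(=O)C/C(OC(=O)C(=O)COC(C)=O)=C\2 | intermediate
23 | (1S,4R,5E,10R)-13-acetoxy-10-hydroxy-8-oxo-1,4-epoxygermacra-5,7(11)-dien-12,6-olide | O=C1C[C@@](C)(O)[C@@H]2CC[C@](C)(/C=C3/OC(=O)C(COC(C)=O)=C31)O2 | intermediate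
24 | (1S,4R,5E,8S,10R)-13-acetoxy-8,10-dihydroxy-1,4-epoxygermacra-5,7(11)-dien-12,6-olide | O[C@H]1C[C@@](C)(O)[C@@H]2CC[C@](C)(/C=C3/OC(=O)C(COC(C)=O)=C31)O2 | intermediate
25 | CNP0516045.1, (1S,4R,5E,8S,10R)-13-acetoxy-10-hydroxy-8-(methacryloyloxy)-1,4-epoxygermacra-5,7(11)-dien-12,6-olide | C=C(C)C(=O)O[C@H]1C[C@@](C)(O)[C@@H]2CC[C@](C)(/C=C3/OC(=O)C(COC(C)=O)=C31)O2 | target

Total steps: 15. Longest linear sequence: 14 (steps 1–11 and 13–15; step 12 prepares the acyl donor).

**Steps most likely to fail**

Step 10 (anionic oxy-Cope ring expansion). The potassium alkoxide may take the silyl group from the enol ether oxygen instead of rearranging, or the alkynyl group may have entered endo in step 7, so that the two π systems are trans and cannot reach a concerted transition state. The fallback is a stepwise ionic ring expansion that does not depend on the C5/C10 relative configuration and sets out from hydroxy ketone 13. KN(SiMe3)2 (1 equiv) in THF at –78 to 0 °C should trigger a strain-driven retro-aldol cleavage of C5–C10 to the ring-opened enolate of 3-ethoxy-1-[(2S,5R)-5-methyl-5-(2-oxopropyl)oxolan-2-yl]prop-2-yn-1-one F1. Its methyl-side enolate, held cis on ring A, should add to the β-carbon of the ethoxy ynone (intramolecular Michael addition) to give (1S,8R)-4-ethoxy-8-methyl-11-oxabicyclo[6.2.1]undec-3-ene-2,6-dione F2. Soft enolisation with iPr3SiOTf/Et3N should give the conjugated dienol ether (1S,8R)-4-ethoxy-8-methyl-6-[(triisopropylsilyl)oxy]-11-oxabicyclo[6.2.1]undeca-3,5-dien-2-one F3. MeMgBr followed by mild acid should then give (1S,2R,8R)-2-hydroxy-2,8-dimethyl-6-[(triisopropylsilyl)oxy]-11-oxabicyclo[6.2.1]undec-5-en-4-one F4, the conjugated isomer of 18, which is taken through the conditions of step 13 and comes back to the route at 23.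

Step 13 (enol acylation and intramolecular Knoevenagel condensation). The fluoride-generated enolate may be acylated on carbon, may expel the ring A oxygen by β-elimination before it is trapped, or the β-hydroxy ketone may suffer retro-aldol cleavage under the basic conditions. The fallback forms the C7–C11 bond first and the lactone second, setting out from 18. Ethyl 3-acetoxy-2-oxopropanoate F5 would be made from ethyl bromopyruvate and KOAc. Deprotonation of 18 with LiN(SiMe3)2 (2.1 equiv, THF, –78 °C; C7–H is α to the ketone and allylic) and aldol addition to F5 should give ethyl 3-acetoxy-2-hydroxy-2-[(1S,2R,6E,8R)-2-hydroxy-2,8-dimethyl-4-oxo-6-(triisopropylsilyloxy)-11-oxabicyclo[6.2.1]undec-6-en-5-yl]propanoate F6. Bu4NF buffered with AcOH should then remove the silyl group, let the enol oxygen lactonise onto the ethyl ester and eliminate water across C7–C11, which comes back to the route at 23.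

Step 11 (methyl addition and enol ether hydrolysis). Attack may occur on the wrong face of C10 if the chelate does not form, and the new tertiary allylic alcohol may ionise during hydrolysis of the enol ether and lose water to the transposed enone. The fallback lets the dehydration happen and delivers the C10 oxygen under catalyst control, setting out from 16. MeMgBr and then TsOH should give (1S,6E,8R)-4,8-dimethyl-6-[(triisopropylsilyl)oxy]-11-oxabicyclo[6.2.1]undeca-3,6-dien-2-one F7, which is the C9=C10 enone of the C8 ketone in germacrane numbering. Conjugate borylation with B2pin2 under a chiral bisphosphine–CuCl catalyst (monovalent copper, NaOtBu, MeOH), with the ligand enantiomer chosen to place boron on the required face, should give the tertiary boronate (1S,2S,6E,8R)-2,8-dimethyl-2-(4,4,5,5-tetramethyl-1,3,2-dioxaborolan-2-yl)-6-[(triisopropylsilyl)oxy]-11-oxabicyclo[6.2.1]undec-6-en-4-one F8. Oxidation with NaBO3 (retention) comes back to the route at 18.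

Further compounds
F1 | step 10 | 3-ethoxy-1-[(2S,5R)-5-methyl-5-(2-oxopropyl)oxolan-2-yl]prop-2-yn-1-one | CCOC#CC(=O)[C@@H]1CC[C@](C)(CC(C)=O)O1
F2 | step 10 | (1S,8R)-4-ethoxy-8-methyl-11-oxabicyclo[6.2.1]undec-3-ene-2,6-dione | CCOC1=CC(=O)[C@@H]2CC[C@](C)(CC(=O)C1)O2
F3 | step 10 | (1S,8R)-4-ethoxy-8-methyl-6-[(triisopropylsilyl)oxy]-11-oxabicyclo[6.2.1]undeca-3,5-dien-2-one | CCOC1=CC(=O)[C@@H]2CC[C@](C)(CC(O[Si](C(C)C)(C(C)C)C(C)C)=C1)O2
F4 | step 10 | (1S,2R,8R)-2-hydroxy-2,8-dimethyl-6-[(triisopropylsilyl)oxy]-11-oxabicyclo[6.2.1]undec-5-en-4-one | O=C1C[C@@](C)(O)[C@@H]2CC[C@](C)(CC(O[Si](C(C)C)(C(C)C)C(C)C)=C1)O2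
F5 | step 13 | ethyl 3-acetoxy-2-oxopropanoate | CCOC(=O)C(=O)COC(C)=O
F6 | step 13 | ethyl 3-acetoxy-2-hydroxy-2-[(1S,2R,6E,8R)-2-hydroxy-2,8-dimethyl-4-oxo-6-(triisopropylsilyloxy)-11-oxabicyclo[6.2.1]undec-6-en-5-yl]propanoate | C[C@]12CC[C@H](O1)[C@](C)(O)CC(=O)C(C(O)(COC(C)=O)C(=O)OCC)/C(O[Si](C(C)C)(C(C)C)C(C)C)=C\2
F7 | step 11 | (1S,6E,8R)-4,8-dimethyl-6-[(triisopropylsilyl)oxy]-11-oxabicyclo[6.2.1]undeca-3,6-dien-2-one | C[C@]12CC[C@H](O1)C(C)=CC(=O)C/C(O[Si](C(C)C)(C(C)C)C(C)C)=C\2
F8 | step 11 | (1S,2S,6E,8R)-2,8-dimethyl-2-(4,4,5,5-tetramethyl-1,3,2-dioxaborolan-2-yl)-6-[(triisopropylsilyl)oxy]-11-oxabicyclo[6.2.1]undec-6-en-4-one | C[C@]12CC[C@H](O1)[C@](C)(B3OC(C)(C)C(C)(C)O3)CC(=O)C/C(O[Si](C(C)C)(C(C)C)C(C)C)=C\2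
A1 | direct plan | (R)-linalool | CC(C)=CCC[C@](C)(C=C)O
A2 | direct plan | cis-furanoid linalool oxide, 2-[(2S,5R)-5-ethenyl-5-methyloxolan-2-yl]propan-2-ol | CC(C)(O)[C@@H]1CC[C@](C)(C=C)O1
A3 | direct plan | 1-[(2S,5R)-5-{[3-(2-bromoacetyl)-4-{[tert-butyl(dimethyl)silyl]oxymethyl}furan-2-yl]methyl}-5-methyloxolan-2-yl]ethan-1-one | CC(=O)[C@@H]1CC[C@](C)(Cc2occ(CO[Si](C)(C)C(C)(C)C)c2C(=O)CBr)O1
A4 | direct plan | (1S,4R,10R)-13-{[tert-butyl(dimethyl)silyl]oxy}-10-hydroxy-1,4:6,12-diepoxygermacra-6,11-dien-8-one | O=C1C[C@@](C)(O)[C@@H]2CC[C@](C)(Cc3occ(CO[Si](C)(C)C(C)(C)C)c31)O2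
A5 | direct plan | (1S,4R,8S,10R)-13-{[tert-butyl(dimethyl)silyl]oxy}-6,10-dihydroxy-8-(methacryloyloxy)-1,4-epoxygermacr-7(11)-en-12,6-olide (C6 epimers) | C=C(C)C(=O)O[C@H]1C[C@@](C)(O)[C@@H]2CC[C@](C)(CC3(O)OC(=O)C(CO[Si](C)(C)C(C)(C)C)=C31)O2
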